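(All runs come from a simulation with constants of no real substance, and the scatter is random.)

Target leads side product at the first east reading, 9.7 % against 5.0 %, and trails it at the last, 18.9 % against 34.5 %, so a share read from these flasks tells how far each has gone as well as how hot it stands.

| setting | east | west | Monday's | Saturday's | Thursday's | Tuesday's | Friday's | Sunday's |
|---|---|---|---|---|---|---|---|---|
| starting material | 21 mM | 32 mM | 42 mM | 42 mM | 42 mM | 42 mM | 42 mM | 42 mM |
| partner | 75.6 mM | 75.6 mM | 75.6 mM | 75.6 mM | 75.6 mM | 75.6 mM | 75.6 mM | 75.6 mM |
| second substrate | 42 mM | 42 mM | 42.0 mM | 42.0 mM | 42.0 mM | 42.0 mM | 42.0 mM | 42.0 mM |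
| protic impurity | 21 mM | 21 mM | 21.0 mM | 21.0 mM | 21.0 mM | 21.0 mM | 21.0 mM | 21.0 mM |
| temperature | 5 °C | 49 °C | 40 °C | 5 °C | −15 °C | 25 °C | 65 °C | −5 °C |
| remark | run made earlier | run made earlier |  |  |  |  |  |  |
| time |  |  | 50 min | 50 min | 50 min | 50 min | 50 min | 50 min |

| run | time / min | target / % | side product / % | starting material / % |
|---|---|---|---|---|
| east | 25.0 | 9.7 | 5.0 | 85.5 |
| east | 50.0 | 13.7 | 11.5 | 73.9 |
| east | 80.0 | 16.6 | 21.9 | 61.2 |
| east | 120 | 18.9 | 34.5 | 46.8 |
| west | 1.50 | 27.1 | 11.5 | 62.3 |
| west | 5.00 | 39.8 | 37.9 | 22.5 |
| west | 8.00 | 40.1 | 49.6 | 9.5 |
| west | 12.0 | 41.4 | 54.6 | 3.2 |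

(readings scatter by 0.5 percentage points)

* ranking by share of target in all that became target or side product, from high to low, at 50 min (Monday's / Saturday's / Thursday's / Tuesday's / Friday's / Sunday's)
* the same order at 2.5 min (Monday's / Saturday's / Thursday's / Tuesday's / Friday's / Sunday's)
* the share of target in all that became target or side product of the flask you put first, at 50 min
* the share of target in all that became target or side product of the flask you put last, at 50 min

- a species is counted by the starting material in it: one side product counts as two

I take it that target is eaten by starting material as it forms, and I carry one quantity, the ceiling, the plateau of this consecutive reaction. If the rising target curve is replaced by its mean, half the reading, then side product formed over target formed before loss equals [target] over the ceiling. The first readings give 4.97 mM in east and 24.8 mM in west, and a straight line in inverse temperature carries this to Thursday's, where the [target] at which target is eaten as fast as it forms is 2.00 mM.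

For you at the bench: starting material falls at 0.00605 /min in east and 0.298 /min in west, so by the same line Thursday's will have converted 1.37 mM when you read it, less than its ceiling, and I expect a share of 64.0 %. Do not leave it standing past the reading, since the converted amount keeps growing against that ceiling.

The forecast gives Thursday's > Sunday's > Friday's > Saturday's > Monday's > Tuesday's and, at 2.5 min, Thursday's > Sunday's > Saturday's > Tuesday's > Monday's > Friday's, with 63 % (from 54 % to 72 %) and 18 % (from 12 % to 26 %), calling the cold flasks “barely converted and still selective”; my 64.0 % stands just above that 63 %.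

The flasks give Thursday's > Sunday's > Friday's > Saturday's > Monday's > Tuesday's and Thursday's > Sunday's > Saturday's > Tuesday's > Monday's > Friday's, with 69.9 % and 21.4 %.

    starting material + target → side product (k = 2.60 /M/min, Ea = 42.0 kJ/mol)
    partner + protic impurity → quenched reagent (k = 11.9 /M/min, Ea = 59.0 kJ/mol)
    second substrate + partner → second product (k = 0.0549 /M/min, Ea = 72.0 kJ/mol)
    starting material + partner → target (k = 0.634 /M/min, Ea = 70.0 kJ/mol)
    (constants at 25 °C)

Thursday's shows 69.9 % because it is read at the time given and not at ten times as long, where the same flask shows 15.5 %. At the time given its 2.17 % of target and 0.934 % of side product read as a ceiling of 2.57 mM, somewhat above my 2.00 mM. Left the longer time, Thursday's holds 2.00 mM of target, level with that 2.00 mM, and the ceiling over the converted amount gives 15.5 % against the simulated share of 15.5 %.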